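**Strategy.** The route rests on cutting the C2–C3 bond of the pyrrolidine-2,4-dione ring: C3 is the α-carbon of the C4 ketone and C2 a carbamoyl carbon on N1. Because the C4 oxygen and N1 sit on adjacent carbons (C4, C5), C2 can first be tied to both as a cyclic enol carbamate (a 5-alkylidene-oxazolidin-2-one) made from a propargylic amine and CO2. In one pot, base then breaks the temporary O–C2 bond to an isocyanate/enolate pair that recloses through carbon, turning the oxazolidinone into the tetramic acid. The C5 centre comes from a sulfinimine addition; both CCl3-bearing centres come from trichloromethyllithium additions to enantiomeric N-crotonyl sultams. C3-methylation and N-acylation finish the target.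

Key step: step 11

Assumption (remark on the chemistry): LiCCl3 is taken to add to the N-crotonyl (2R)-sultam on the Cβ face that gives the (3S) adduct, and the alkynyl Grignard reagent to add to the (R)-sulfinyl imine through the closed magnesium chelate; if either sense proves opposite, the antipodal auxiliary (both are commercial) is used in that step and nothing else changes.

**Route**

Step 1
Reactants: 1 (1S)-(−)-2,10-camphorsultam [(2R)-bornane-10,2-sultam]; 2 (E)-but-2-enoyl chloride
Product: 3 (2R)-N-[(E)-but-2-enoyl]bornane-10,2-sultam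
Conditions: NaH, toluene, 0 °C → rt
Reagents that add atoms: none
Why: N-acylation of the sultam sodium salt with an acid chloride (Oppolzer acylation); no stereocentre is formed and the (E)-alkene is kept.

Step 2
Reactants: 3 (2R)-N-[(E)-but-2-enoyl]bornane-10,2-sultam
Product: 4 (2R)-N-[(3S)-4,4,4-trichloro-3-methylbutanoyl]bornane-10,2-sultam
Conditions: CHCl3, n-BuLi, THF, −105 °C; then 3, −105 → −78 °C; AcOH
Reagents that add atoms: chloroform ClC(Cl)Cl
Why: Conjugate (Michael) addition of LiCCl3, kept below its carbenoid decomposition temperature, to the lithium-chelated s-cis N-enoyl sultam; the auxiliary shields one Cβ face and should set the C3 centre as (S), and the adduct can be enriched by crystallisation.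

Step 3
Reactants: 4 (2R)-N-[(3S)-4,4,4-trichloro-3-methylbutanoyl]bornane-10,2-sultam
Product: 5 (3S)-4,4,4-trichloro-3-methylbutanoic acid
Conditions: LiOH, H2O2, THF/H2O, 0 °C; aq. Na2SO3; then 1 M HCl
Reagents that add atoms: hydrogen peroxide OO
Why: Hydroperoxide cleavage of the N-acyl sultam (acyl substitution at the exocyclic carbonyl); the weakly basic LiOOH should spare the base-sensitive CCl3–CH unit, and the β-stereocentre is not enolisable.

Step 4
Reactants: 5 (3S)-4,4,4-trichloro-3-methylbutanoic acid
Product: 6 (3S)-4,4,4-trichloro-3-methylbutanoyl chloride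
Conditions: (COCl)2, DMF (cat.), CH2Cl2, 0 °C → rt
Reagents that add atoms: oxalyl chloride ClC(=O)C(=O)Cl
Why: Vilsmeier-type activation of the acid gives the acid chloride under non-basic conditions without touching the stereocentre.

Step 5
Reactants: 7 (1R)-(+)-2,10-camphorsultam [(2S)-bornane-10,2-sultam]; 2 (E)-but-2-enoyl chloride
Product: 8 (2S)-N-[(E)-but-2-enoyl]bornane-10,2-sultam
Conditions: NaH, toluene, 0 °C → rt
Reagents that add atoms: none
Why: Same Oppolzer N-acylation as step 1, in the enantiomeric auxiliary series.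

Step 6
Reactants: 8 (2S)-N-[(E)-but-2-enoyl]bornane-10,2-sultam
Product: 9 (2S)-N-[(3R)-4,4,4-trichloro-3-methylbutanoyl]bornane-10,2-sultam
Conditions: CHCl3, n-BuLi, THF, −105 °C; then 8, −105 → −78 °C; AcOH
Reagents that add atoms: chloroform ClC(Cl)Cl
Why: Mirror image of step 2: auxiliary-controlled Michael addition of LiCCl3 should set the C3 centre as (R), the later side-chain centre of the target.

Step 7
Reactants: 9 (2S)-N-[(3R)-4,4,4-trichloro-3-methylbutanoyl]bornane-10,2-sultam
Product: 10 (3R)-4,4,4-trichloro-3-methylbutanal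
Conditions: i-Bu2AlH, CH2Cl2, −78 °C; aq. potassium sodium tartrate
Reagents that add atoms: none
Why: Partial reduction of the N-acyl sultam: the chelated tetrahedral aluminate should persist at −78 °C and release the aldehyde only on work-up, so over-reduction is avoided and the β-centre is untouched.

Step 8
Reactants: 10 (3R)-4,4,4-trichloro-3-methylbutanal; 11 (R)-2-methylpropane-2-sulfinamide
Product: 12 (R)-N-[(1E,3R)-4,4,4-trichloro-3-methylbutylidene]-2-methylpropane-2-sulfinamide
Conditions: CuSO4, CH2Cl2, rt
Reagents that add atoms: none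
Why: Ellman condensation; CuSO4 acts as mild Lewis acid and water scavenger and should give the (E)-N-sulfinyl aldimine without base-mediated loss of the β-CCl3 group.

Step 9
Reactants: 12 (R)-N-[(1E,3R)-4,4,4-trichloro-3-methylbutylidene]-2-methylpropane-2-sulfinamide; 13 prop-1-ynylmagnesium bromide
Product: 14 (R)-N-[(4R,6R)-7,7,7-trichloro-6-methylhept-2-yn-4-yl]-2-methylpropane-2-sulfinamide
Conditions: CH2Cl2 (13 added as THF solution), −78 → −20 °C; aq. NH4Cl
Reagents that add atoms: none
Why: Ellman 1,2-addition of an alkynyl Grignard reagent through a six-membered chelate (Mg on the sulfinyl oxygen) in a non-coordinating solvent; the (R)-sulfinyl group directs the alkynyl group to one imine face and should set C4 as (R) (the later C5), the remote C6 centre having little influence.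

Step 10
Reactants: 14 (R)-N-[(4R,6R)-7,7,7-trichloro-6-methylhept-2-yn-4-yl]-2-methylpropane-2-sulfinamide
Product: 15 (4R,6R)-7,7,7-trichloro-6-methylhept-2-yn-4-amine
Conditions: HCl (4 M in dioxane), MeOH, 0 °C → rt; then aq. NaHCO3
Reagents that add atoms: none
Why: Acidic methanolysis of the N–S bond (sulfinyl transfer to methanol) frees the primary propargylic amine without affecting the alkyne, the CCl3 group or either stereocentre.

Step 11
Reactants: 15 (4R,6R)-7,7,7-trichloro-6-methylhept-2-yn-4-amine
Product: 18 (5R)-4-hydroxy-3-methyl-5-[(2R)-3,3,3-trichloro-2-methylpropyl]-1,5-dihydro-2H-pyrrol-2-one, via (Z)-5-ethylidene-oxazolidinone 16 (not isolated), via potassium isocyanato enolate 17 (not isolated)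
Conditions: AgOAc (5 mol %), CO2 (1 atm), DMSO, 25 °C; Ar purge; then t-BuOK (1.1 equiv), 25 → 40 °C; 1 M HCl
Reagents that add atoms: carbon dioxide O=C=O
Why: AgOAc activates the alkyne of the carbamate formed from 15 and CO2, and anti 5-exo-dig attack of the carbamate oxygen followed by protodeargentation should give the (Z)-enol carbamate 16, in which the future C4 oxygen and N1 are tied together through the future C2 carbonyl. Deprotonation of the N–H (the most acidic site) by t-BuOK then triggers E1cB cleavage of the O–C2 bond to the isocyanato enolate 17; its reclosure through oxygen is reversible, whereas attack of the enolate carbon on the isocyanate carbon, a 5-(enolendo)-exo-dig closure that forms the C2–C3 bond, is not, and proton transfer from C3 stores 18 as its tetramate. The closest known reaction type is the silver-catalysed CO2 incorporation into propargylic amines with base-mediated rearrangement of the 5-alkylidene-oxazolidin-2-ones to tetramic acids, established with DBU for arylmethylidene cases; the alkyl-substituted enolate here is a poorer leaving group, hence the stronger base in the second stage. No new stereocentre results (C3 is enolised), and C5 is carried through because nitrogen is deprotonated before any carbon acid and the product is held as the weakly basic tetramate. The step needs 5-exo over 6-endo O-cyclisation (secured by silver activation of the carbamate/alkyne pair), C- over O-carbamoylation (secured thermodynamically, the enol carbamate being the only reversible outcome) and survival of the CCl3–CH unit (secured by using one equivalent of base, consumed at once by the N–H).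

Step 12
Reactants: 18 (5R)-4-hydroxy-3-methyl-5-[(2R)-3,3,3-trichloro-2-methylpropyl]-1,5-dihydro-2H-pyrrol-2-one
Product: 19 (5R)-3,3-dimethyl-5-[(2R)-3,3,3-trichloro-2-methylpropyl]pyrrolidine-2,4-dione
Conditions: MeI, K2CO3, acetone, rt
Reagents that add atoms: iodomethane CI
Why: C-alkylation of the ambident tetramate (a cyclic 2-substituted 1,3-dicarbonyl anion) with the soft electrophile MeI should create the quaternary C3; no stereocentre is formed and carbonate is too weak to enolise C5.

Step 13
Reactants: 19 (5R)-3,3-dimethyl-5-[(2R)-3,3,3-trichloro-2-methylpropyl]pyrrolidine-2,4-dione; 6 (3S)-4,4,4-trichloro-3-methylbutanoyl chloride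
Product: 20 (5R)-3,3-dimethyl-1-[(3S)-4,4,4-trichloro-3-methylbutanoyl]-5-[(2R)-3,3,3-trichloro-2-methylpropyl]pyrrolidine-2,4-dione
Conditions: LiN(SiMe3)2 (1.0 equiv), THF, −78 °C; then 6, −78 °C; AcOH, −78 °C
Reagents that add atoms: none
Why: N-acylation of the lithium lactamate with an acid chloride (imide formation); kinetic N–H deprotonation with exactly one equivalent of base at −78 °C and a cold acidic quench should protect the C5 centre, which lies between the ketone and the imide nitrogen.

**Compound list**

1 | (1S)-(−)-2,10-camphorsultam [(2R)-bornane-10,2-sultam] | CC1(C)[C@@H]2CC[C@]13CS(=O)(=O)N[C@@H]3C2 | starting material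
2 | (E)-but-2-enoyl chloride (crotonyl chloride) | C/C=C/C(=O)Cl | starting material
3 | (2R)-N-[(E)-but-2-enoyl]bornane-10,2-sultam | CC1(C)[C@@H]2CC[C@]13CS(=O)(=O)N(C(=O)/C=C/C)[C@@H]3C2 | intermediate
4 | (2R)-N-[(3S)-4,4,4-trichloro-3-methylbutanoyl]bornane-10,2-sultam | CC1(C)[C@@H]2CC[C@]13CS(=O)(=O)N(C(=O)C[C@H](C)C(Cl)(Cl)Cl)[C@@H]3C2 | intermediate
5 | (3S)-4,4,4-trichloro-3-methylbutanoic acid | OC(=O)C[C@H](C)C(Cl)(Cl)Cl | intermediate
6 | (3S)-4,4,4-trichloro-3-methylbutanoyl chloride | ClC(=O)C[C@H](C)C(Cl)(Cl)Cl | intermediate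
7 | (1R)-(+)-2,10-camphorsultam [(2S)-bornane-10,2-sultam] | CC1(C)[C@H]2CC[C@@]13CS(=O)(=O)N[C@H]3C2 | starting material
8 | (2S)-N-[(E)-but-2-enoyl]bornane-10,2-sultam | CC1(C)[C@H]2CC[C@@]13CS(=O)(=O)N(C(=O)/C=C/C)[C@H]3C2 | intermediate
9 | (2S)-N-[(3R)-4,4,4-trichloro-3-methylbutanoyl]bornane-10,2-sultam | CC1(C)[C@H]2CC[C@@]13CS(=O)(=O)N(C(=O)C[C@@H](C)C(Cl)(Cl)Cl)[C@H]3C2 | intermediate
10 | (3R)-4,4,4-trichloro-3-methylbutanal | O=CC[C@@H](C)C(Cl)(Cl)Cl | intermediate
11 | (R)-2-methylpropane-2-sulfinamide | CC(C)(C)[S@@](=O)N | starting material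
12 | (R)-N-[(1E,3R)-4,4,4-trichloro-3-methylbutylidene]-2-methylpropane-2-sulfinamide | CC(C)(C)[S@@](=O)/N=C/C[C@@H](C)C(Cl)(Cl)Cl | intermediate
13 | prop-1-ynylmagnesium bromide | CC#C[Mg]Br | starting material
14 | (R)-N-[(4R,6R)-7,7,7-trichloro-6-methylhept-2-yn-4-yl]-2-methylpropane-2-sulfinamide | CC#C[C@H](N[S@](=O)C(C)(C)C)C[C@@H](C)C(Cl)(Cl)Cl | intermediate
15 | (4R,6R)-7,7,7-trichloro-6-methylhept-2-yn-4-amine | CC#C[C@H](N)C[C@@H](C)C(Cl)(Cl)Cl | intermediate
16 | (4R,5Z)-5-ethylidene-4-[(2R)-3,3,3-trichloro-2-methylpropyl]-1,3-oxazolidin-2-one (not isolated) | C/C=C1\OC(=O)N[C@@H]1C[C@@H](C)C(Cl)(Cl)Cl | intermediate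
17 | potassium (2Z,4R,6R)-7,7,7-trichloro-4-isocyanato-6-methylhept-2-en-3-olate (not isolated) | C/C=C(\[O-])[C@H](N=C=O)C[C@@H](C)C(Cl)(Cl)Cl.[K+] | intermediate
18 | (5R)-4-hydroxy-3-methyl-5-[(2R)-3,3,3-trichloro-2-methylpropyl]-1,5-dihydro-2H-pyrrol-2-one (3-methyltetramic acid, enol tautomer of the 2,4-dione) | CC1=C(O)[C@@H](C[C@@H](C)C(Cl)(Cl)Cl)NC1=O | intermediate
19 | (5R)-3,3-dimethyl-5-[(2R)-3,3,3-trichloro-2-methylpropyl]pyrrolidine-2,4-dione | CC1(C)C(=O)[C@@H](C[C@@H](C)C(Cl)(Cl)Cl)NC1=O | intermediate
20 | (5R)-3,3-dimethyl-1-[(3S)-4,4,4-trichloro-3-methylbutanoyl]-5-[(2R)-3,3,3-trichloro-2-methylpropyl]pyrrolidine-2,4-dione | C[C@H](C[C@@H]1C(=O)C(C)(C)C(=O)N1C(=O)C[C@H](C)C(Cl)(Cl)Cl)C(Cl)(Cl)Cl | target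

**Step count.** Total: 13 steps. Longest linear sequence: 9 steps (steps 5 to 13, from sultam 7).

**Steps most likely to fail**

1. Step 11 (key step). The N-metalated enol carbamate may fail to fragment, the transient isocyanate may be captured intermolecularly (urea and oligomer formation), or the exocyclic double bond may shift into the ring under base with loss of the C5 centre. The fallback sets out from 16, isolated after the silver stage before any base is added, and comes back at 20. Compound 16 would be N-acylated with 6 (Et3N, DMAP cat., CH2Cl2, 0 °C) to the N-acyl enol carbamate F1, whose ring carbonyl is then an imide-activated enol ester and whose nitrogen can no longer be deprotonated. DMAP (1 equiv, MeCN, 40 °C) should open the ring to an enolate/N-acyl carbamoylpyridinium ion pair that recloses through carbon (Steglich-type O→C acyl transfer, still forming the C2–C3 bond) to the N-acyl 3-methyltetramic acid F2. C-methylation of F2 (MeI, K2CO3, acetone, rt) would then give 20, replacing steps 12 and 13.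

2. Step 12. Alkylation at oxygen of the ambident tetramate may compete with alkylation at C3. The fallback installs the second methyl group before the ring reorganisation, so that the quaternary C3 is created in the C–C closure itself; it sets out from 15 and comes back at 19. Iodo-carboxylative cyclisation of 15 (t-BuOI, CO2 1 atm, MeCN, −20 °C; anti addition) would give the (E)-iodoalkylidene oxazolidinone F3. Negishi methylation (MeZnCl, Pd(PPh3)4 cat., THF, rt) would give the isopropylidene oxazolidinone F4. F4 would then be rearranged as in step 11 (t-BuOK, THF/DMSO, 25 → 40 °C; 1 M HCl) to give 19 directly.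

3. Step 13. Proton transfer from the more acidic C5–H of the imide product to unreacted lactamate may erode the C5 configuration, and acylation at oxygen may compete. The fallback avoids any free amide anion; it sets out from 19 and comes back at 20. Compound 19 would be silylated on nitrogen (Me3SiCl, Et3N, CH2Cl2, rt) to the N-trimethylsilyl lactam F5. F5 would be heated with 6 (toluene, 80 °C), acyl-for-silyl exchange giving 20 under neutral conditions.

**Further compounds**

F1 | step 11 | (4R,5Z)-5-ethylidene-3-[(3S)-4,4,4-trichloro-3-methylbutanoyl]-4-[(2R)-3,3,3-trichloro-2-methylpropyl]-1,3-oxazolidin-2-one | C/C=C1\OC(=O)N(C(=O)C[C@H](C)C(Cl)(Cl)Cl)[C@@H]1C[C@@H](C)C(Cl)(Cl)Cl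
F2 | step 11 | (5R)-4-hydroxy-3-methyl-1-[(3S)-4,4,4-trichloro-3-methylbutanoyl]-5-[(2R)-3,3,3-trichloro-2-methylpropyl]-1,5-dihydro-2H-pyrrol-2-one | CC1=C(O)[C@@H](C[C@@H](C)C(Cl)(Cl)Cl)N(C(=O)C[C@H](C)C(Cl)(Cl)Cl)C1=O
F3 | step 12 | (4R,5E)-5-(1-iodoethylidene)-4-[(2R)-3,3,3-trichloro-2-methylpropyl]-1,3-oxazolidin-2-one | C/C(I)=C1\OC(=O)N[C@@H]1C[C@@H](C)C(Cl)(Cl)Cl
F4 | step 12 | (4R)-5-(propan-2-ylidene)-4-[(2R)-3,3,3-trichloro-2-methylpropyl]-1,3-oxazolidin-2-one | CC(C)=C1OC(=O)N[C@@H]1C[C@@H](C)C(Cl)(Cl)Cl
F5 | step 13 | (5R)-3,3-dimethyl-5-[(2R)-3,3,3-trichloro-2-methylpropyl]-1-(trimethylsilyl)pyrrolidine-2,4-dione | CC1(C)C(=O)[C@@H](C[C@@H](C)C(Cl)(Cl)Cl)N([Si](C)(C)C)C1=O
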